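## The problem

The target is a trans-fused bicyclo[5.3.0]decene of the daucane type. Cyclopentane ring A (C1–C5) shares the C1–C5 bond with cycloheptene ring B (C1, C5, C6–C10), which holds the methyl-bearing C8=C9 alkene; the fusion carbon C1 is quaternary and carries a methyl group. Locants used throughout: C1 fusion carbon with methyl, C2 CH(OAc), C3 CH2, C4 C(OH)(i-Pr), C5 fusion CH, C6 CH(O-veratroyl), C7 CH2, C8(Me)=C9, C10 CH(OAc); β is the face of the C1 methyl, α the opposite face. Six stereocentres (C1, C2, C4, C5, C6, C10) must be set, and all four carbons that flank the fusion bond carry oxygen. These oxygens end in three different states (two acetates, one veratroate, one free tertiary alcohol), so C6 has to be acylated apart from C2 and C10. The C4 hydroxyl is β and the C2 and C6 oxygens are α, each 1,3-anti to it, so a free C4 hydroxyl can deliver hydride to ketones at C2 and C6. C5–H is α and can be set next to C6, but the quaternary C1 and C10 lie outside this relay and need their own control. The esters will not survive organometallic or hydride reagents, the C10 oxygen is allylic to a trisubstituted alkene and ionises in acid, and the C4 carbinol is a tertiary aldol whenever C2 or C6 is a ketone. The enabling feature is that, with C6 at the ketone level written as its enol ether C5=C6, ring B is a cyclohepta-1,4-diene (C5=C6, C8=C9). Its C1–C10 bond is the σ bond formed in a cis-divinylcyclopropane rearrangement, and its C6–C7 bond is the one a C6 alkoxycarbene makes when it cyclopropanates a C7=C8 alkene.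

## Retrosynthesis

**Acetates and C2.** Target 28 is cut at the two acetyl C–O bonds to triol 27, and 27 at the C10 silyl ether to 26. The acetates are put on last because no hydride or organometallic step can follow them. The C2 carbinol of 26 comes from ketone 25 by hydride delivery from the β C4 hydroxyl. The C10 oxygen must stay silylated in that step, because a free α C10 hydroxyl would direct hydride to the wrong face of C2. Ketone 25 comes from dioxolane 24 by hydrolysis.

**Veratroate and C6.** Ester 24 is cut at the C6–O acyl bond to diol 22 and veratroyl chloride 23. Diol 22 has only one secondary hydroxyl, so no selectivity is asked of the acylation. The C6 carbinol of 22 comes from β-hydroxy ketone 21 by the same hydroxyl-directed reduction, and 21 from dimethyl ketal 20. Unmasking C6 (acyclic ketal) before C2 (dioxolane) is what separates the veratroate from the acetates. An undirected reduction of a C6 ketone would be expected to attack anti to the C1 methyl and give the wrong 6β alcohol.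

**Isopropyl group and C4.** Carbinol 20 is cut at the C4–isopropyl bond to ketone 19, which comes from alcohol 18 by oxidation. During the addition C6 must be sp3 and must not be a carbonyl; a C5=C6 enol ether next to a C4 carbinol would collapse to an enone on hydrolysis. The enol ether is therefore turned into the dimethyl ketal 18 by addition of methanol to 17, which also sets C5–H and frees the C4 hydroxyl from its triethylsilyl ether. Compound 17 comes from 16 by silylation, and 16 from allylsilane 15 by Tamao oxidation with retention. The C4 ether is triethylsilyl and the C10 ether tert-butyldimethylsilyl so that mild acid removes only the former.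

**Ring B (key disconnection).** Enol ether 15 is cut at C1–C10 (retro-Cope, to cyclopropane 14) and at C6–C7 and C6–C8 (retro carbene transfer), giving carbene complex 9 and silyl diene 13. Compared with closing ring B on a finished ring A by a carbonyl addition or metathesis, this cut removes the seven-membered ring, the quaternary C1 and the C10 stereocentre in one step. It leaves an achiral four-carbon diene and a cyclopentene with one stereocentre. The forward reaction must transfer the carbene to the terminal alkene of 13, rearrange through a boat with the C1 methyl inside, and bond C10 to C1 anti to the C4 silyloxy group.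

**Carbene complex.** Complex 9 is cut at C5–C6 and at the carbene O–methyl bond to bromide 6, Cr(CO)6 and a methylating agent. Bromide 6 comes from bromo enone 5 by ketalisation, 5 from silyl ether 4 by allylic oxidation, 4 from alcohol 3, 3 from bromo enone 2 by enantioselective reduction, and 2 from 3-methylcyclopent-2-en-1-one 1. Bromine serves twice: it makes the alkenyl side the large group in the reduction and is the handle for lithiation. A 4-silyloxy-2-methylcyclopentenone from a furan precursor was set aside because it would need halogenation at the enone β carbon, for which no dependable method is known. The ketal at C2 is symmetric towards both ring faces, so only C4 controls the key step.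

**Diene.** Diene 13 is cut at the C10–Si bond to 2-methylbut-1-en-3-yne 10 and chlorodimethylsilane 11; the chlorosilane 12 is exchanged for the isopropoxysilane that the Tamao oxidation needs.

## Roads not taken

**Alternative 1: Buchner reaction.** The cut is at C1–C5 and C1–C10. A rhodium carbenoid from the diazo ketone A1 (2-diazo-5-(2,6-dimethoxy-4-methylphenyl)-6-methyl-5-(triethylsilyloxy)heptan-3-one) would add across the ipso–ortho bond of the arene and open to the cycloheptatrienone A2.
- Merits: both rings form in one catalytic step, and every carbon and all four oxygens of the target are in place, with isopropyl already on C4. A1 is short to make from 3,5-dimethoxytoluene. In step count to the bicyclic skeleton and in metal economy this road is better than the chosen plan.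
- Weak points: a carbenoid flanked by a methyl group tends to undergo 1,2-hydride shift to the enone. The bond to be cyclopropanated is fully substituted and bears a methoxy group. The C1 configuration rests only on the difference between silyloxy and isopropyl at C4.
- After the key step: A2 is a triene with two enol ethers. C5, C6 and C10 would all have to be set on it, and two alkenes removed while C8=C9 is kept, with nothing in the molecule to guide this.
- Comparison: the chosen plan uses stoichiometric chromium and an untested rearrangement. Against that it leaves one enol ether instead of two and fixes C10 relative to C1 in the ring-forming step.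

**Alternative 2: C–H insertion on a cycloheptenone.** The cut is at C2–C3. The diazomethyl ketone A3, a cycloheptenone that already holds C1, C5 and C6, would give a rhodium carbenoid that inserts into a C–H bond of the (4-methoxybenzyloxy)methyl group on C1, giving the trans-fused dione A4.
- Merits: insertion next to an ether oxygen to form a cyclopentanone is a reliable catalytic reaction. The ring fusion and C6 are fixed beforehand. This is better than the chosen plan in that no stereocentre of ring B depends on a new reaction.
- Weak points: A3 needs a seven-membered ring with three contiguous stereocentres, one quaternary, before the key step, which is long. The ether oxygen can capture the carbenoid as a six-membered oxonium ylide and shift the benzyl group. The benzylic C–H bonds, the enone and the alkene are further competitors, and the C2 configuration is decided in the insertion.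
- After the key step: A4 still needs the isopropyl addition at C4, a stereoselective reduction at C10 and the protecting-group changes, so the later part is no shorter.
- Comparison: the chosen plan makes the difficult ring from two small fragments in one step, at the price of a key step without direct precedent.

**Alternative 3: Nozaki–Hiyama–Kishi closure.** The cut is at C9–C10. The iodo aldehyde A5 would be treated with CrCl2 and catalytic NiCl2; the alkenylchromium species adds to the C10 aldehyde and closes ring B to the triol A6, which is identical with 27.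
- Merits: the reaction is known, tolerates free hydroxyls and the ester, and ends one acetylation from the target. In precedent and in the length of the sequence after the key step this road is clearly better.
- Weak points: A5 is a fully substituted cyclopentane with four stereocentres (two quaternary) and a side chain with the C6 stereocentre and a (Z)-trisubstituted alkenyl iodide. Nearly the whole synthesis lies before the key step and is linear. The neopentyl aldehyde is a β-hydroxy aldehyde prone to retro-aldol cleavage. The C10 configuration comes from an unguided carbonyl addition in a medium ring and may need an oxidation–reduction repair.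
- Comparison: the chosen plan sets C10 stereospecifically from the alkene geometry and builds ring B early from simple fragments.

Key step: step 8

Remark: in the compound names the locants C1–C10 are those of the target, β is the face of the C1 methyl and α the opposite face.

Assumption: in the oxazaborolidine reduction of 2 the bromoalkenyl carbon acts as the large substituent, as for 2-bromocycloalkenones in general, so the (R)-catalyst gives the (S)-alcohol.

## Route

Step 1
Reactants: 1 3-methylcyclopent-2-en-1-one
Product: 2 2-bromo-3-methylcyclopent-2-en-1-one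
Conditions: Br2, CH2Cl2, 0 °C; then Et3N, 0 °C to rt
Reagents that add atoms: bromine, BrBr
Why: α-Bromination of a cyclic enone by addition of bromine and elimination of HBr from the dibromide; standard for cyclopentenones.

Step 2
Reactants: 2 2-bromo-3-methylcyclopent-2-en-1-one
Product: 3 (S)-2-bromo-3-methylcyclopent-2-en-1-ol
Conditions: (R)-1-methyl-3,3-diphenyltetrahydro-1H,3H-pyrrolo[1,2-c][1,3,2]oxazaborole (10 mol %), BH3·SMe2, THF, −20 °C
Reagents that add atoms: none
Why: Corey–Bakshi–Shibata reduction; the bromoalkenyl carbon is the large group, so the (R)-catalyst should deliver hydride to the face that gives the (S)-carbinol, the future C4.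

Step 3
Reactants: 3 (S)-2-bromo-3-methylcyclopent-2-en-1-ol
Product: 4 (S)-[(2-bromo-3-methylcyclopent-2-en-1-yl)oxy]triethylsilane
Conditions: Et3SiCl, imidazole, CH2Cl2, 0 °C to rt
Reagents that add atoms: chlorotriethylsilane, CC[Si](Cl)(CC)CC
Why: Silylation of a secondary allylic alcohol; the triethylsilyl group is chosen because it can later be removed by mild acid beside a tert-butyldimethylsilyl ether.

Step 4
Reactants: 4 (S)-[(2-bromo-3-methylcyclopent-2-en-1-yl)oxy]triethylsilane
Product: 5 (S)-3-bromo-2-methyl-4-[(triethylsilyl)oxy]cyclopent-2-en-1-one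
Conditions: CrO3, 3,5-dimethylpyrazole, CH2Cl2, −20 °C
Reagents that add atoms: chromium trioxide, O=[Cr](=O)=O
Why: Allylic oxidation of a cyclopentene to the enone; the ring CH2 next to the methyl-bearing alkene carbon is the only open secondary allylic position, while the carbinol C–H is shielded by the silyl ether and deactivated by the neighbouring bromine; the stereocentre is untouched.

Step 5
Reactants: 5 (S)-3-bromo-2-methyl-4-[(triethylsilyl)oxy]cyclopent-2-en-1-one
Product: 6 (S)-[(7-bromo-6-methyl-1,4-dioxaspiro[4.4]non-6-en-8-yl)oxy]triethylsilane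
Conditions: Me3SiOCH2CH2OSiMe3, Me3SiOTf (5 mol %), CH2Cl2, −78 to −20 °C
Reagents that add atoms: 1,2-bis(trimethylsilyloxy)ethane, C[Si](C)(C)OCCO[Si](C)(C)C
Why: Noyori ketalisation under aprotic conditions; the tetrasubstituted alkene cannot migrate and the silyl ether should survive catalytic silyl triflate at low temperature.

Step 6
Reactants: 6 (S)-[(7-bromo-6-methyl-1,4-dioxaspiro[4.4]non-6-en-8-yl)oxy]triethylsilane
Product: 9 pentacarbonyl{methoxy[(8S)-6-methyl-8-(triethylsilyloxy)-1,4-dioxaspiro[4.4]non-6-en-7-yl]methylidene}chromium, via vinyllithium 7 (not isolated), via lithium acylchromate 8 (not isolated)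
Conditions: t-BuLi (2.1 equiv), Et2O, −78 °C; Cr(CO)6, −78 to 0 °C; then Me3OBF4, CH2Cl2, 0 °C
Reagents that add atoms: hexacarbonylchromium, O=C=[Cr](=C=O)(=C=O)(=C=O)(=C=O)=C=O; trimethyloxonium tetrafluoroborate, C[O+](C)C.F[B-](F)(F)F
Why: Fischer carbene synthesis: bromine–lithium exchange, addition of the alkenyllithium to a CO ligand and O-methylation of the acyl chromate; the stereocentre is not involved.

Step 7
Reactants: 10 2-methylbut-1-en-3-yne; 11 chlorodimethylsilane
Product: 13 (E)-isopropoxydimethyl(3-methylbuta-1,3-dien-1-yl)silane, via dienylchlorosilane 12 (not isolated)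
Conditions: Pt2[(CH2=CHSiMe2)2O]3 (0.1 mol %), neat, 0 °C to rt; then i-PrOH, Et3N, Et2O, 0 °C
Reagents that add atoms: propan-2-ol, CC(C)O
Why: Platinum-catalysed syn hydrosilylation of the terminal alkyne, which reacts before the 1,1-disubstituted alkene and puts silicon at the terminus with (E) geometry; alcoholysis of the Si–Cl bond then installs the alkoxy group needed for the later oxidation.

Step 8
Reactants: 9 pentacarbonyl{methoxy[(8S)-6-methyl-8-(triethylsilyloxy)-1,4-dioxaspiro[4.4]non-6-en-7-yl]methylidene}chromium; 13 (E)-isopropoxydimethyl(3-methylbuta-1,3-dien-1-yl)silane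
Product: 15 10α-[isopropoxy(dimethyl)silyl]-6-methoxy-1β,8-dimethyl-4β-(triethylsilyloxy)bicyclo[5.3.0]deca-5,8-dien-2-one ethylene ketal, via dialkenylcyclopropane 14 (not isolated)
Conditions: 13 (3 equiv), degassed toluene, 100 °C, sealed tube; then air, filtration
Reagents that add atoms: none
Why: Proposed new method: loss of CO from the zerovalent chromium carbene 9 lets the terminal C7=C8 alkene of 13 coordinate, the carbene carbon C6 bonds to the unsubstituted C7, and reductive elimination from the chromacyclobutane forms C6–C8 and closes cyclopropane 14; the closest known reaction type is the formal (4+3) annulation of alkenyl(alkoxy)carbene chromium complexes with 1,3-dienes by cyclopropanation and Cope rearrangement, which has not been shown for a carbene whose alkene terminus is fully substituted. Ring B is then closed by a [3,3]-sigmatropic shift of the cis-dialkenyl isomer of 14 through a boat transition state, which forms C1–C10 as the cyclopropane bond C6–C8 breaks and leaves the C5=C6 enol ether and the C8=C9 alkene. The (E) geometry of the vinylsilane and the ring geometry of C5=C1 place silicon and C2 both outside the boat, so the silyl group on C10 ends cis to C2 and trans to the C1 methyl. The configuration of C1 is controlled by the C4 silyloxy group, because C10 should bond to the cyclopentene face opposite to it. The stereoisomers of 14 should interconvert at this temperature by homolysis of the C6–C8 bond, which is flanked by a methoxy and two alkenyl groups, so all material can drain through the favoured boat. Carbene transfer must go to the 1,1-disubstituted alkene and not to the vinylsilane, which the open CH2 terminus and the bulk of the silylated alkene should secure. Diels–Alder addition to the carbene's own alkene, the usual competitor, is shut off because that alkene is tetrasubstituted. The C1 methyl lies inside the boat and raises the barrier, hence the temperature near 100 °C.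

Step 9
Reactants: 15 10α-[isopropoxy(dimethyl)silyl]-6-methoxy-1β,8-dimethyl-4β-(triethylsilyloxy)bicyclo[5.3.0]deca-5,8-dien-2-one ethylene ketal
Product: 16 10α-hydroxy-6-methoxy-1β,8-dimethyl-4β-(triethylsilyloxy)bicyclo[5.3.0]deca-5,8-dien-2-one ethylene ketal
Conditions: KF, KHCO3, 30% H2O2, THF/MeOH, rt to 40 °C
Reagents that add atoms: hydrogen peroxide, OO
Why: Tamao oxidation of the alkoxysilane with retention at carbon, known for allylic alkoxysilanes; it is run first because the allylsilane would not survive the acid of step 11, and the basic medium leaves the enol ether and ketal alone.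

Step 10
Reactants: 16 10α-hydroxy-6-methoxy-1β,8-dimethyl-4β-(triethylsilyloxy)bicyclo[5.3.0]deca-5,8-dien-2-one ethylene ketal
Product: 17 10α-(tert-butyldimethylsilyloxy)-6-methoxy-1β,8-dimethyl-4β-(triethylsilyloxy)bicyclo[5.3.0]deca-5,8-dien-2-one ethylene ketal
Conditions: t-BuMe2SiOTf, 2,6-lutidine, CH2Cl2, −78 to 0 °C
Reagents that add atoms: tert-butyldimethylsilyl trifluoromethanesulfonate, CC(C)(C)[Si](C)(C)OS(=O)(=O)C(F)(F)F
Why: Silyl triflate silylation of a hindered neopentyl allylic alcohol under basic conditions that spare the enol ether; the ether masks C10 through the oxidation, the organometallic step and both directed reductions.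

Step 11
Reactants: 17 10α-(tert-butyldimethylsilyloxy)-6-methoxy-1β,8-dimethyl-4β-(triethylsilyloxy)bicyclo[5.3.0]deca-5,8-dien-2-one ethylene ketal
Product: 18 10α-(tert-butyldimethylsilyloxy)-4β-hydroxy-6,6-dimethoxy-1β,8-dimethyl-5α-H-bicyclo[5.3.0]dec-8-en-2-one ethylene ketal
Conditions: pyridinium p-toluenesulfonate (0.2 equiv), MeOH/CH2Cl2, 0 °C to rt
Reagents that add atoms: methanol, CO
Why: Acid-catalysed addition of methanol to the enol ether through the C6 oxocarbenium ion; C5 should be protonated on the α face, away from the β C1 methyl and the β C4 silyloxy group, which sets the trans fusion. The triethylsilyl ether is then cleaved by the same acid, while the hindered tert-butyldimethylsilyl ether and the dioxolane should remain.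

Step 12
Reactants: 18 10α-(tert-butyldimethylsilyloxy)-4β-hydroxy-6,6-dimethoxy-1β,8-dimethyl-5α-H-bicyclo[5.3.0]dec-8-en-2-one ethylene ketal
Product: 19 10α-(tert-butyldimethylsilyloxy)-6,6-dimethoxy-1β,8-dimethyl-5α-H-bicyclo[5.3.0]dec-8-ene-2,4-dione 2-ethylene ketal
Conditions: Dess–Martin periodinane, NaHCO3, CH2Cl2, 0 °C to rt
Reagents that add atoms: none
Why: Dess–Martin oxidation of the only free hydroxyl; the buffered, non-basic medium should leave the C5 stereocentre next to the new ketone intact.

Step 13
Reactants: 19 10α-(tert-butyldimethylsilyloxy)-6,6-dimethoxy-1β,8-dimethyl-5α-H-bicyclo[5.3.0]dec-8-ene-2,4-dione 2-ethylene ketal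
Product: 20 10α-(tert-butyldimethylsilyloxy)-4β-hydroxy-4α-isopropyl-6,6-dimethoxy-1β,8-dimethyl-5α-H-bicyclo[5.3.0]dec-8-en-2-one ethylene ketal
Conditions: i-PrMgCl, CeCl3, THF, −78 to −40 °C
Reagents that add atoms: isopropylmagnesium chloride, CC(C)[Mg]Cl
Why: Organocerium addition to an enolisable ketone; the nucleophile should enter on the α face, past the C5 hydrogen and away from the β C1 methyl and the C6 ketal carbon, giving the 4β hydroxyl; the low basicity suppresses enolisation towards C5 and loss of methoxide from C6.

Step 14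
Reactants: 20 10α-(tert-butyldimethylsilyloxy)-4β-hydroxy-4α-isopropyl-6,6-dimethoxy-1β,8-dimethyl-5α-H-bicyclo[5.3.0]dec-8-en-2-one ethylene ketal
Product: 21 10α-(tert-butyldimethylsilyloxy)-4β-hydroxy-4α-isopropyl-1β,8-dimethyl-5α-H-bicyclo[5.3.0]dec-8-ene-2,6-dione 2-ethylene ketal
Conditions: pyridinium p-toluenesulfonate (cat.), acetone/H2O, 0 °C to rt
Reagents that add atoms: water, O
Why: Selective hydrolysis of the acyclic dimethyl ketal, which is far more labile than the dioxolane; in 21 C6 lies trans to the α isopropyl group, so any equilibration at C5 should favour the required trans fusion.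

Step 15
Reactants: 21 10α-(tert-butyldimethylsilyloxy)-4β-hydroxy-4α-isopropyl-1β,8-dimethyl-5α-H-bicyclo[5.3.0]dec-8-ene-2,6-dione 2-ethylene ketal
Product: 22 10α-(tert-butyldimethylsilyloxy)-4β,6α-dihydroxy-4α-isopropyl-1β,8-dimethyl-5α-H-bicyclo[5.3.0]dec-8-en-2-one ethylene ketal
Conditions: Me4NBH(OAc)3, AcOH/MeCN, −30 to 0 °C
Reagents that add atoms: none
Why: Evans–Saksena reduction: the C4 hydroxyl exchanges onto boron and delivers hydride within the molecule to the β face of C6, giving the 6α alcohol (1,3-anti diol).

Step 16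
Reactants: 22 10α-(tert-butyldimethylsilyloxy)-4β,6α-dihydroxy-4α-isopropyl-1β,8-dimethyl-5α-H-bicyclo[5.3.0]dec-8-en-2-one ethylene ketal; 23 3,4-dimethoxybenzoyl chloride
Product: 24 10α-(tert-butyldimethylsilyloxy)-4β-hydroxy-4α-isopropyl-1β,8-dimethyl-2-oxo-5α-H-bicyclo[5.3.0]dec-8-en-6α-yl 3,4-dimethoxybenzoate 2-ethylene ketal
Conditions: Et3N, 4-(dimethylamino)pyridine, CH2Cl2, 0 °C to rt
Reagents that add atoms: none
Why: Acylation of the only secondary hydroxyl with the acid chloride under nucleophilic catalysis; the tertiary C4 hydroxyl should not react.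

Step 17
Reactants: 24 10α-(tert-butyldimethylsilyloxy)-4β-hydroxy-4α-isopropyl-1β,8-dimethyl-2-oxo-5α-H-bicyclo[5.3.0]dec-8-en-6α-yl 3,4-dimethoxybenzoate 2-ethylene ketal
Product: 25 10α-(tert-butyldimethylsilyloxy)-4β-hydroxy-4α-isopropyl-1β,8-dimethyl-2-oxo-5α-H-bicyclo[5.3.0]dec-8-en-6α-yl 3,4-dimethoxybenzoate
Conditions: pyridinium p-toluenesulfonate (0.2 equiv), acetone/H2O, 50 °C
Reagents that add atoms: water, O
Why: Mild acid hydrolysis of the dioxolane with acetone as acceptor for the diol; a weak acid is used to spare the tertiary aldol, the allylic silyl ether and the ester.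

Step 18
Reactants: 25 10α-(tert-butyldimethylsilyloxy)-4β-hydroxy-4α-isopropyl-1β,8-dimethyl-2-oxo-5α-H-bicyclo[5.3.0]dec-8-en-6α-yl 3,4-dimethoxybenzoate
Product: 26 10α-(tert-butyldimethylsilyloxy)-2α,4β-dihydroxy-4α-isopropyl-1β,8-dimethyl-5α-H-bicyclo[5.3.0]dec-8-en-6α-yl 3,4-dimethoxybenzoate
Conditions: Me4NBH(OAc)3, AcOH/MeCN, −20 °C to rt
Reagents that add atoms: none
Why: Second Evans–Saksena reduction: hydride is delivered from the β C4 hydroxyl to the β face of the neopentyl C2 ketone and gives the 2α alcohol; the C10 oxygen is silylated so that it cannot direct from the α face, and the ester is inert to the acyloxyborohydride.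

Step 19
Reactants: 26 10α-(tert-butyldimethylsilyloxy)-2α,4β-dihydroxy-4α-isopropyl-1β,8-dimethyl-5α-H-bicyclo[5.3.0]dec-8-en-6α-yl 3,4-dimethoxybenzoate
Product: 27 2α,4β,10α-trihydroxy-4α-isopropyl-1β,8-dimethyl-5α-H-bicyclo[5.3.0]dec-8-en-6α-yl 3,4-dimethoxybenzoate
Conditions: HF·pyridine, pyridine/THF, 0 °C to rt
Reagents that add atoms: none
Why: Fluoride cleavage of the silyl ether under buffered, weakly acidic conditions that should neither move the benzoate nor ionise the allylic alcohol.

Step 20
Reactants: 27 2α,4β,10α-trihydroxy-4α-isopropyl-1β,8-dimethyl-5α-H-bicyclo[5.3.0]dec-8-en-6α-yl 3,4-dimethoxybenzoate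
Product: 28 (1R,2S,4R,5S,6S,10R)-2,10-diacetoxy-4-hydroxy-4-isopropyl-1,8-dimethylbicyclo[5.3.0]dec-8-en-6-yl 3,4-dimethoxybenzoate
Conditions: Ac2O, 4-(dimethylamino)pyridine, pyridine, rt
Reagents that add atoms: acetic anhydride, CC(=O)OC(C)=O
Why: Acetylation of the two secondary hydroxyls at C2 and C10; the tertiary C4 hydroxyl should stay free under these conditions.

## Compound list

1 | 3-methylcyclopent-2-en-1-one | CC1=CC(=O)CC1 | starting material
2 | 2-bromo-3-methylcyclopent-2-en-1-one | CC1=C(Br)C(=O)CC1 | intermediate
3 | (S)-2-bromo-3-methylcyclopent-2-en-1-ol | CC1=C(Br)[C@@H](O)CC1 | intermediate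
4 | (S)-[(2-bromo-3-methylcyclopent-2-en-1-yl)oxy]triethylsilane | CC1=C(Br)[C@@H](O[Si](CC)(CC)CC)CC1 | intermediate
5 | (S)-3-bromo-2-methyl-4-[(triethylsilyl)oxy]cyclopent-2-en-1-one | CC1=C(Br)[C@@H](O[Si](CC)(CC)CC)CC1=O | intermediate
6 | (S)-[(7-bromo-6-methyl-1,4-dioxaspiro[4.4]non-6-en-8-yl)oxy]triethylsilane | CC1=C(Br)[C@@H](O[Si](CC)(CC)CC)CC12OCCO2 | intermediate
7 | [(8S)-6-methyl-8-(triethylsilyloxy)-1,4-dioxaspiro[4.4]non-6-en-7-yl]lithium (not isolated) | [Li]C1=C(C)C2(OCCO2)C[C@@H]1O[Si](CC)(CC)CC | intermediate
8 | lithium pentacarbonyl{[(8S)-6-methyl-8-(triethylsilyloxy)-1,4-dioxaspiro[4.4]non-6-en-7-yl]carbonyl}chromate (not isolated) | [Li+].[O-]C(=[Cr](=C=O)(=C=O)(=C=O)(=C=O)=C=O)C1=C(C)C2(OCCO2)C[C@@H]1O[Si](CC)(CC)CC | intermediate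
9 | pentacarbonyl{methoxy[(8S)-6-methyl-8-(triethylsilyloxy)-1,4-dioxaspiro[4.4]non-6-en-7-yl]methylidene}chromium | COC(=[Cr](=C=O)(=C=O)(=C=O)(=C=O)=C=O)C1=C(C)C2(OCCO2)C[C@@H]1O[Si](CC)(CC)CC | intermediate
10 | 2-methylbut-1-en-3-yne | CC(=C)C#C | starting material
11 | chlorodimethylsilane | C[SiH](C)Cl | starting material
12 | (E)-chlorodimethyl(3-methylbuta-1,3-dien-1-yl)silane (not isolated) | C=C(C)/C=C/[Si](C)(C)Cl | intermediate
13 | (E)-isopropoxydimethyl(3-methylbuta-1,3-dien-1-yl)silane | C=C(C)/C=C/[Si](C)(C)OC(C)C | intermediate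
14 | 1-methoxy-2-methyl-1-[(8S)-6-methyl-8-(triethylsilyloxy)-1,4-dioxaspiro[4.4]non-6-en-7-yl]-2-[(E)-2-(isopropoxydimethylsilyl)ethenyl]cyclopropane (not isolated; stereoisomers at the two substituted ring carbons, the cis-dialkenyl ones rearrange) | COC1(CC1(C)/C=C/[Si](C)(C)OC(C)C)C2=C(C)C3(OCCO3)C[C@@H]2O[Si](CC)(CC)CC | intermediate
15 | 10α-[isopropoxy(dimethyl)silyl]-6-methoxy-1β,8-dimethyl-4β-(triethylsilyloxy)bicyclo[5.3.0]deca-5,8-dien-2-one ethylene ketal | COC=2CC(C)=C[C@@H]([Si](C)(C)OC(C)C)[C@@]3(C)C4(OCCO4)C[C@H](O[Si](CC)(CC)CC)C=23 | intermediate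
16 | 10α-hydroxy-6-methoxy-1β,8-dimethyl-4β-(triethylsilyloxy)bicyclo[5.3.0]deca-5,8-dien-2-one ethylene ketal | COC=2CC(C)=C[C@@H](O)[C@@]3(C)C4(OCCO4)C[C@H](O[Si](CC)(CC)CC)C=23 | intermediate
17 | 10α-(tert-butyldimethylsilyloxy)-6-methoxy-1β,8-dimethyl-4β-(triethylsilyloxy)bicyclo[5.3.0]deca-5,8-dien-2-one ethylene ketal | COC=2CC(C)=C[C@@H](O[Si](C)(C)C(C)(C)C)[C@@]3(C)C4(OCCO4)C[C@H](O[Si](CC)(CC)CC)C=23 | intermediate
18 | 10α-(tert-butyldimethylsilyloxy)-4β-hydroxy-6,6-dimethoxy-1β,8-dimethyl-5α-H-bicyclo[5.3.0]dec-8-en-2-one ethylene ketal | COC2(OC)CC(C)=C[C@@H](O[Si](C)(C)C(C)(C)C)[C@@]3(C)C4(OCCO4)C[C@H](O)[C@H]23 | intermediate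
19 | 10α-(tert-butyldimethylsilyloxy)-6,6-dimethoxy-1β,8-dimethyl-5α-H-bicyclo[5.3.0]dec-8-ene-2,4-dione 2-ethylene ketal | COC2(OC)CC(C)=C[C@@H](O[Si](C)(C)C(C)(C)C)[C@@]3(C)C4(OCCO4)CC(=O)[C@H]23 | intermediate
20 | 10α-(tert-butyldimethylsilyloxy)-4β-hydroxy-4α-isopropyl-6,6-dimethoxy-1β,8-dimethyl-5α-H-bicyclo[5.3.0]dec-8-en-2-one ethylene ketal | COC2(OC)CC(C)=C[C@@H](O[Si](C)(C)C(C)(C)C)[C@@]3(C)C4(OCCO4)C[C@@](O)(C(C)C)[C@H]23 | intermediate
21 | 10α-(tert-butyldimethylsilyloxy)-4β-hydroxy-4α-isopropyl-1β,8-dimethyl-5α-H-bicyclo[5.3.0]dec-8-ene-2,6-dione 2-ethylene ketal | O=C2CC(C)=C[C@@H](O[Si](C)(C)C(C)(C)C)[C@@]3(C)C4(OCCO4)C[C@@](O)(C(C)C)[C@H]23 | intermediate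
22 | 10α-(tert-butyldimethylsilyloxy)-4β,6α-dihydroxy-4α-isopropyl-1β,8-dimethyl-5α-H-bicyclo[5.3.0]dec-8-en-2-one ethylene ketal | O[C@H]2CC(C)=C[C@@H](O[Si](C)(C)C(C)(C)C)[C@@]3(C)C4(OCCO4)C[C@@](O)(C(C)C)[C@H]23 | intermediate
23 | 3,4-dimethoxybenzoyl chloride (veratroyl chloride) | COc1ccc(C(Cl)=O)cc1OC | starting material
24 | 10α-(tert-butyldimethylsilyloxy)-4β-hydroxy-4α-isopropyl-1β,8-dimethyl-2-oxo-5α-H-bicyclo[5.3.0]dec-8-en-6α-yl 3,4-dimethoxybenzoate 2-ethylene ketal | COc1ccc(C(=O)O[C@H]2CC(C)=C[C@@H](O[Si](C)(C)C(C)(C)C)[C@@]3(C)C4(OCCO4)C[C@@](O)(C(C)C)[C@H]23)cc1OC | intermediate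
25 | 10α-(tert-butyldimethylsilyloxy)-4β-hydroxy-4α-isopropyl-1β,8-dimethyl-2-oxo-5α-H-bicyclo[5.3.0]dec-8-en-6α-yl 3,4-dimethoxybenzoate | COc1ccc(C(=O)O[C@H]2CC(C)=C[C@@H](O[Si](C)(C)C(C)(C)C)[C@@]3(C)C(=O)C[C@@](O)(C(C)C)[C@H]23)cc1OC | intermediate
26 | 10α-(tert-butyldimethylsilyloxy)-2α,4β-dihydroxy-4α-isopropyl-1β,8-dimethyl-5α-H-bicyclo[5.3.0]dec-8-en-6α-yl 3,4-dimethoxybenzoate | COc1ccc(C(=O)O[C@H]2CC(C)=C[C@@H](O[Si](C)(C)C(C)(C)C)[C@@]3(C)[C@@H](O)C[C@@](O)(C(C)C)[C@H]23)cc1OC | intermediate
27 | 2α,4β,10α-trihydroxy-4α-isopropyl-1β,8-dimethyl-5α-H-bicyclo[5.3.0]dec-8-en-6α-yl 3,4-dimethoxybenzoate | COc1ccc(C(=O)O[C@H]2CC(C)=C[C@@H](O)[C@@]3(C)[C@@H](O)C[C@@](O)(C(C)C)[C@H]23)cc1OC | intermediate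
28 | (1R,2S,4R,5S,6S,10R)-2,10-diacetoxy-4-hydroxy-4-isopropyl-1,8-dimethylbicyclo[5.3.0]dec-8-en-6-yl 3,4-dimethoxybenzoate (2α,10α-diacetoxy, 4β-hydroxy, 5α-H, 6α-ester) | COc1ccc(C(=O)O[C@H]2CC(C)=C[C@@H](OC(C)=O)[C@@]3(C)[C@@H](OC(C)=O)C[C@@](O)(C(C)C)[C@H]23)cc1OC | target

## Step count and risks

Total steps: 20. Longest linear sequence: 19 steps (steps 1–6 and 8–20); step 7 supplies the diene.

**Step 8 (key step, proposed new method).**
- Most likely failure: the hindered, fully substituted alkenylcarbene decomposes after CO loss (CO insertion, carbene coupling) faster than it is captured by the diene, so that no cyclopropane is formed. A slow rearrangement with the methyl group inside the boat is the second concern.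
- Fallback, setting out from 6 and returning at 14, using only known reaction types:
  - Bromide 6 would be lithiated as in step 6 (7) and acylated with the Weinreb amide (E)-N-methoxy-N,2-dimethyl-4-[isopropoxy(dimethyl)silyl]but-2-enamide F1. F1 would be made from N-methoxy-N-methylmethacrylamide and allyl(isopropoxy)dimethylsilane by cross-metathesis with the second-generation Grubbs catalyst.
  - The acylation would give the dienone (E)-4-[isopropoxy(dimethyl)silyl]-2-methyl-1-[(8S)-6-methyl-8-(triethylsilyloxy)-1,4-dioxaspiro[4.4]non-6-en-7-yl]but-2-en-1-one F2.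
  - Deprotonation at the silylated γ carbon (KN(SiMe3)2, THF/DMPU) and O-methylation of the dienolate (MeOTf) would give the methoxytriene 7-[(3E)-4-(isopropoxydimethylsilyl)-1-methoxy-2-methylbuta-1,3-dienyl]-6-methyl-8-(triethylsilyloxy)-1,4-dioxaspiro[4.4]non-6-ene F3.
  - Et2Zn/CH2I2 would add methylene to its electron-rich enol ether double bond to give cyclopropane 14, which is heated to 15 as in step 8.

**Step 4.**
- Most likely failure: oxidation at the silyloxy-bearing allylic carbon (which returns 2 after loss of silicon), or allylic transposition with loss of bromine.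
- Fallback, from 4 to 5: a polar ene pathway instead of a chromium oxidant. SeO2 with t-BuOOH should attack the bromine-bearing alkene carbon and place oxygen on the ring CH2 on the methyl side, giving the allylic alcohol (4S)-3-bromo-2-methyl-4-[(triethylsilyl)oxy]cyclopent-2-en-1-ol F4. Oxidation with MnO2 then gives 5.

**Step 11.**
- Most likely failure: poor facial selectivity in the protonation of C5, giving the cis-fused ketal, or ionisation of the allylic C4 oxygen before the enol ether is consumed.
- Fallback, from 17 to 18, under thermodynamic control: hydrolysis with aqueous oxalic acid in THF at 0 °C would give the ketone 10α-(tert-butyldimethylsilyloxy)-1β,8-dimethyl-4β-(triethylsilyloxy)-5α-H-bicyclo[5.3.0]dec-8-ene-2,6-dione 2-ethylene ketal F5. Its C5 centre would be equilibrated with a mild base (Et3N, MeOH) towards the trans fusion that a seven-ring ketone next to the fusion is expected to prefer. HC(OMe)3, MeOH and pyridinium p-toluenesulfonate would then give 18.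

**Step 13.**
- Most likely failure: enolisation towards C5 or β-hydride reduction by the secondary organometallic, or attack on the β face.
- Fallback, from 19 to 20: isopropenylmagnesium bromide with CeCl3, a smaller sp2 nucleophile without β-hydrogens on a saturated carbon, would give the carbinol 10α-(tert-butyldimethylsilyloxy)-4β-hydroxy-4α-isopropenyl-6,6-dimethoxy-1β,8-dimethyl-5α-H-bicyclo[5.3.0]dec-8-en-2-one ethylene ketal F6. Hydrogenation of its 1,1-disubstituted alkene with RhCl(PPh3)3 and H2, which should leave the trisubstituted ring alkene, gives 20.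

**Step 15.**
- Most likely failure: slow exchange of the hindered tertiary hydroxyl onto boron, so that external hydride attacks from the α face and the C6 epimer forms.
- Fallback, from 21 to 24, which uses that outcome: NaBH4 in MeOH would be used on purpose to give the 6β alcohol 10α-(tert-butyldimethylsilyloxy)-4β,6β-dihydroxy-4α-isopropyl-1β,8-dimethyl-5α-H-bicyclo[5.3.0]dec-8-en-2-one ethylene ketal F7. Mitsunobu esterification with 3,4-dimethoxybenzoic acid (PPh3, diisopropyl azodicarboxylate) would install the ester with inversion and give 24 directly.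

## Further compounds

F1 | step 8 | (E)-N-methoxy-N,2-dimethyl-4-[isopropoxy(dimethyl)silyl]but-2-enamide | CON(C)C(=O)/C(C)=C/C[Si](C)(C)OC(C)C
F2 | step 8 | (E)-4-[isopropoxy(dimethyl)silyl]-2-methyl-1-[(8S)-6-methyl-8-(triethylsilyloxy)-1,4-dioxaspiro[4.4]non-6-en-7-yl]but-2-en-1-one | C/C(=C\C[Si](C)(C)OC(C)C)C(=O)C1=C(C)C2(OCCO2)C[C@@H]1O[Si](CC)(CC)CC
F3 | step 8 | (8S)-7-[(3E)-4-(isopropoxydimethylsilyl)-1-methoxy-2-methylbuta-1,3-dienyl]-6-methyl-8-(triethylsilyloxy)-1,4-dioxaspiro[4.4]non-6-ene (enol ether geometry not fixed) | COC(=C(C)/C=C/[Si](C)(C)OC(C)C)C1=C(C)C2(OCCO2)C[C@@H]1O[Si](CC)(CC)CC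
F4 | step 4 | (4S)-3-bromo-2-methyl-4-[(triethylsilyl)oxy]cyclopent-2-en-1-ol (both C1 epimers) | CC1=C(Br)[C@@H](O[Si](CC)(CC)CC)CC1O
F5 | step 11 | 10α-(tert-butyldimethylsilyloxy)-1β,8-dimethyl-4β-(triethylsilyloxy)-5α-H-bicyclo[5.3.0]dec-8-ene-2,6-dione 2-ethylene ketal | O=C2CC(C)=C[C@@H](O[Si](C)(C)C(C)(C)C)[C@@]3(C)C4(OCCO4)C[C@H](O[Si](CC)(CC)CC)[C@H]23
F6 | step 13 | 10α-(tert-butyldimethylsilyloxy)-4β-hydroxy-4α-isopropenyl-6,6-dimethoxy-1β,8-dimethyl-5α-H-bicyclo[5.3.0]dec-8-en-2-one ethylene ketal | COC2(OC)CC(C)=C[C@@H](O[Si](C)(C)C(C)(C)C)[C@@]3(C)C4(OCCO4)C[C@@](O)(C(C)=C)[C@H]23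
F7 | step 15 | 10α-(tert-butyldimethylsilyloxy)-4β,6β-dihydroxy-4α-isopropyl-1β,8-dimethyl-5α-H-bicyclo[5.3.0]dec-8-en-2-one ethylene ketal | O[C@@H]2CC(C)=C[C@@H](O[Si](C)(C)C(C)(C)C)[C@@]3(C)C4(OCCO4)C[C@@](O)(C(C)C)[C@H]23
A1 | alternative 1 | 2-diazo-5-(2,6-dimethoxy-4-methylphenyl)-6-methyl-5-(triethylsilyloxy)heptan-3-one (C5 of the chain is C4 of the target) | CC(=[N+]=[N-])C(=O)C[C@@](O[Si](CC)(CC)CC)(C(C)C)c1c(OC)cc(C)cc1OC
A2 | alternative 1 | 4α-isopropyl-6,10-dimethoxy-1β,8-dimethyl-4β-(triethylsilyloxy)bicyclo[5.3.0]deca-5,7,9-trien-2-one | COC=2C=C(C)C=C(OC)[C@@]3(C)C(=O)C[C@@](O[Si](CC)(CC)CC)(C(C)C)C=23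
A3 | alternative 2 | 6-(tert-butyldimethylsilyloxy)-7-(diazoacetyl)-2-[(4-methoxybenzyloxy)methyl]-2,4-dimethylcyclohept-3-en-1-one (ring carbons 1, 2, 6 and 7 are C10, C1, C6 and C5 of the target) | CC(C)(C)[Si](C)(C)O[C@H]1CC(C)=CC(=O)[C@@](C)(COCc2ccc(OC)cc2)[C@@H]1C(=O)C=[N+]=[N-]
A4 | alternative 2 | 6α-(tert-butyldimethylsilyloxy)-2α-(4-methoxybenzyloxy)-1β,8-dimethyl-5α-H-bicyclo[5.3.0]dec-8-ene-4,10-dione | CC(C)(C)[Si](C)(C)O[C@H]2CC(C)=CC(=O)[C@@]3(C)[C@@H](OCc4ccc(OC)cc4)CC(=O)[C@H]23
A5 | alternative 3 | (Z)-1-(2-formyl-3α,5β-dihydroxy-5α-isopropyl-2β-methylcyclopentyl)-4-iodo-3-methylbut-3-enyl 3,4-dimethoxybenzoate (C1 aldehyde and C9 iodide of the target) | COc1ccc(C(=O)O[C@@H](C/C(C)=C\I)[C@H]2[C@](O)(C(C)C)C[C@H](O)[C@]2(C)C=O)cc1OC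
A6 | alternative 3 | 2α,4β,10α-trihydroxy-4α-isopropyl-1β,8-dimethyl-5α-H-bicyclo[5.3.0]dec-8-en-6α-yl 3,4-dimethoxybenzoate (identical with 27) | COc1ccc(C(=O)O[C@H]2CC(C)=C[C@@H](O)[C@@]3(C)[C@@H](O)C[C@@](O)(C(C)C)[C@H]23)cc1OC
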